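**The decision.** I chose to measure each flask in enzyme-minutes: c(enzyme) times the clock time less 2.00 min, the mean wait of the fed charge. Midnight at the end came to 84.0 µM·min. Time then dropped out of the comparison, since two flasks with equal enzyme-minutes, at the same charge, feed and added ligand, should stand alike.

| flask | starting material | enzyme | added ligand | remark | time |
|---|---|---|---|---|---|
| Wednesday's | 20 mM (fed, over 4.0 min) | 0.048 µM | 12 µM | run made earlier; the fed solution adds 0.10 times the starting volume |  |
| Friday's | 20 mM (fed, over 4.0 min) | 4.5 µM | 12 µM | run made earlier; the fed solution adds 0.10 times the starting volume |  |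
| summer | 20 mM (fed, over 4.0 min) | 0.040 µM | 12 µM | the fed solution adds 0.10 times the starting volume | 30 min |
| autumn | 20 mM (fed, over 4.0 min) | 0.12 µM | 12 µM | the fed solution adds 0.10 times the starting volume | 30 min |
| winter | 20 mM (fed, over 4.0 min) | 0.40 µM | 12 µM | the fed solution adds 0.10 times the starting volume | 30 min |
| dawn | 20 mM (fed, over 4.0 min) | 1.2 µM | 12 µM | the fed solution adds 0.10 times the starting volume | 30 min |
| midnight | 20 mM (fed, over 4.0 min) | 3.0 µM | 12 µM | the fed solution adds 0.10 times the starting volume | 30 min |

- Wednesday's (time / min: target / %, starting material / %): 2.50: 0.4, 62.3; 8.00: 1.1, 99.5; 15.0: 0.5, 99.4; 20.0: 0.7, 99.6; 30.0: 1.0, 99.7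
- Friday's (time / min: target / %, starting material / %): 6.00: 9.1, 89.5; 12.0: 22.3, 78.8; 20.0: 31.2, 68.9; 25.0: 34.6, 65.4; 30.0: 37.3, 63.4

(readings scatter by 0.5 percentage points)

1. amount of target at the end, in percent of the starting material charged for summer, autumn, winter, dawn, midnight, in this order
2. how the row runs (rises, then falls / falls all the way / falls, then rises / rises all the way / hardly changes)

- charges are per starting volume, the dose included; the dosed solution carries all of it
- the analysis behind the earlier runs scatters by 0.5 percentage points, standard deviation
- percentages count the whole charge, also what has not yet gone in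
- "hardly changes" means that all values lie within two and a half points (for a concentration: within two and a half percent of the largest)

**The oddity.** Friday's run carried 93.8 times the enzyme of Wednesday's, yet at 30.0 min its target reading was only 37.3 times Wednesday's reading.

**Clearing it.** Friday's first reading gave 9.1% at 18.0 µM·min. Scaled down to Wednesday's 1.34 µM·min, that line gives 0.679%, within the scatter of the reading 1.0%. Carried on to Friday's end, the same line gives 63.7%, but the flask read 37.3%. So the two runs could be read, within the scatter, as one curve: Wednesday's sat on its straight start, and Friday's had gone round its bend.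

**My reckoning.** Midnight's 84.0 µM·min lay close to Friday's 81.0 µM·min at 20.0 min, so I read about 31.2% for midnight.

**The forecast.** It gave 0.6%, 1.8%, 5.6%, 17% and 32%, so the row rises all the way, judging that “the slowing seems tied to conversion or turnover”. For midnight that stood a little above my reading.

**The result.** The flasks gave 0.646%, 1.92%, 6.12%, 16.3% and 30.8%, so the row rises all the way, with midnight at 84.0 µM·min.

    starting material + enzyme ⇌ starting complex (K = 65.5 /M, k = 88400 /M/s)
    starting complex ⇌ enzyme + target (K = 0.0112 M, k = 7.61 /s)
    enzyme + added ligand ⇌ idle complex, settled at all times (K = 2.30 × 10⁵ /M)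

**Close doses.** Summer at 300 min had 11.9 µM·min and held 6.40% target; winter at 30.0 min had 11.2 µM·min and held 6.12%. The rule needs the catalyst's shares to stay level with its charge, and at 9.00 min the idle complex, an off-cycle form, stood at 53.4% in summer and 51.6% in midnight, the starting complex at 25.2% and 24.7%, the free enzyme at 21.3% and 23.6%. In summer the forward binding step alone had a half-life of 17 min at 30.0 min, yet 99.4% of the starting material was left then.

(The runs stem from a simulated flask with made-up constants.)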